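## Structural features

The target 25 is a single cyclohexene ring, C1 to C6, with one exocyclic carbon, C7, on the alkene carbon C5; the only other rings are the phenyl groups of the two benzoates. Four adjacent oxygen-bearing stereocentres run C6–C1–C2–C3 from one allylic position round to the other, with O1 and O2 cis and both O2/O3 and O1/O6 trans, so that O1 and O2 sit on one face and O3 and O6 on the other (1S,2S,3R,6S). The five oxygens are in three different states: benzoates on O6 and O7, an acetate on O1 alone, and free hydroxyls on O2 and O3. Both benzoates are allylic and can ionise with zerovalent palladium or Lewis acids, the O1 acetate is cis to the free O2 hydroxyl and can shift under base, and the ring can lose oxygen substituents on the way to an arene. In the hydroxy-ketone intermediates of the route the β-oxygen is also open to E1cB loss. The real difficulty is therefore not the carbocycle but placing three acylation states on five oxygens without ambiguity while C3 is set trans to C2. The key step exploits the fact that O2, O1 and O6 reproduce the L-manno triad at C2, C3 and C4 of 1, and that ring C4 can be the methyl carbon of that sugar. Joining that carbon to the former C1, which becomes ring C3, closes ring C1–C6 and leaves a C5 carbonyl that later receives C7.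

## Logic of the disconnections

**25 ⇒ 24.** The O2–Si and O3–Si bonds are cut. The trans-diol is freed last so that no hydroxyl stands beside an ester during any acylation, and 24 has every oxygen capped. The forward step must remove two silyl groups under non-basic conditions, so that the O1 acetate stays on O1 and the allylic benzoates survive.

**24 ⇒ 22 + 23.** The O1–C(acetyl) bond is cut. In 22, O1 is the only free hydroxyl, so the acetate/hydroxyl choice on the cis O1/O2 pair becomes a matter of protecting groups and needs no selectivity. The demand is a mild acylation that does not move the O6 benzoate.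

**22 ⇒ 21.** The O1–CH2(2-naphthyl) bond is cut. This returns O1 to an ether that has been unique since 6, so nothing has to be differentiated at this late stage. The forward cleavage must be oxidative and neutral, because reductive, basic or palladium conditions would touch the allylic benzoates.

**21 ⇒ 19 + 20.** The two acyl C–O bonds at O6 and O7 are cut together. Both hydroxyls need the same acyl group, so one operation serves, and 19 carries no ester at all. The forward step only has to acylate both free hydroxyls completely.

**19 ⇒ 18.** Two C7–H bonds are removed, which raises C7 to the ester level. The hydride reduction is placed before any ester of the target exists, so 18 needs no chemoselectivity among esters. It must be a clean 1,2-reduction of the conjugated ester.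

**18 ⇒ 17.** The O6–CH2(4-methoxyphenyl) bond is cut. This leaves 17 with all four ring oxygens masked for the carbon–carbon bond formation. The forward step must cleave this one ether and leave the 2-naphthylmethyl ether on O1 and both silyl ethers intact.

**17 ⇒ 15 + 16.** The C5–C7 bond is cut. Inserting 16 into the C5–O sulfonate bond of 15 puts the missing carbon on a defined alkene carbon and fixes the C4=C5 position at once. This demands that 15 be formed with the alkene on the C4 side only.

**15 ⇒ 13 (through 14).** The C5–O(triflyl) bond and the C4=C5 π bond go back to the C5 ketone. This removes the alkene and returns to a saturated ring. The forward step must deprotonate at C4 and not at C6, and must not expel the C3 oxygen.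

**13 ⇒ 12.** The O3–Si bond is cut. This returns to the direct product of the ring closure. The silylation must be mild enough for a β-hydroxy ketone.

**12 ⇒ 11.** The C3–C4 ring bond is cut. This opens the carbocycle to acyclic 11, whose three stereocentres are those of 1. The forward aldol must set C3 trans to O2 and must not eliminate.

**11 ⇒ 10 ⇒ 9.** Both carbonyls go back to carbinols, and the chain C1 carbinol then returns to the ring C1–O5 bond of 9. Releasing the ring oxygen by reduction leaves exactly O1 and O5 free, so no further protecting-group step is needed. The double oxidation must not epimerise the α-oxygenated centres.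

**9 ⇒ 7 (through 8).** The anomeric O–allyl bond is cut. The allyl group keeps the anomeric centre masked through all the ether-forming steps. The forward unmasking must be non-acidic, because an acid-labile benzyl-type ether and a silyl ether are present.

**7 ⇒ 6 ⇒ 5.** The O2–Si bond and then the O3–CH2(2-naphthyl) bond are cut. This is the decisive differentiation of the future O1 from the future O2. It demands regioselective alkylation of the equatorial O3 of a cis-diol.

**5 ⇒ 4 ⇒ 3.** The acetonide is restored and the O4–CH2(4-methoxyphenyl) bond is cut. The cis-diol is masked only to single out O4, the future O6. The forward steps are an etherification of a single hydroxyl and an acetal hydrolysis that spares the new ether.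

**3 ⇒ 1 (through 2).** The glycosidic C1–O(allyl) bond and the two acetal C–O bonds are cut, which leads back to 1. The forward steps need only thermodynamic control.

## Other disconnections considered

Alternative 1: The cut removes the C3–O and C6–O bonds together and leads back to the diene ester A2, which (−)-shikimic acid A1 would supply by esterification, acetonide formation and elimination of its C5 hydroxyl. The forward key step is a photo-oxygenation. Excited O2 adds [4+2] across the diene termini anti to the dioxolane and gives endoperoxide A3. Reductive O–O cleavage would then release both oxygens cis to each other and trans to the acetonide, as C3 and C6 require.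
- In favour: A1 already holds all seven carbons and the C1/C2 stereocentres in the correct absolute sense. One pericyclic step would form two C–O bonds and two stereocentres, against one C–C bond and one stereocentre in step 9.
- In favour: a route of roughly ten to twelve steps can be imagined. On step economy this alternative is the better plan.
- Against: A2 is deactivated by the conjugated ester, so the cycloaddition with an electrophilic oxidant should be slow and ene-type hydroperoxidation can compete.
- Against: A3 has a bridgehead C3–H that is vinylogously acidified by the ester and is open to base-induced Kornblum–DeLaMare fragmentation.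
- Against: after O–O cleavage, O3 and O6 are both free and allylic and must be told apart.
- Against: O1 and O2 arrive as one acetonide. The acetate-on-O1, hydroxyl-on-O2 distinction would have to be made late on a cis-diol. The chosen plan settles it at 5 → 6, where cis-diol regiochemistry is well understood.
- Comparison: in structure both plans take the cis O1/O2 pair from the chiral pool, and the chosen plan also takes O6 and has all three already differentiated. In mechanism the suprafacial cycloaddition is at least the equal of the aldol for relative stereocontrol.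

Alternative 2: The cut removes the C6–O(benzoate) bond and contracts the ring to the gem-dibromocyclopropane A5, made by dibromocarbene addition to cyclopentene A4 from the pentose chiral pool. In the forward key step, silver benzoate A6 assists loss of bromide. The cyclopropane opens in a disrotatory sense to a 2-bromocyclohexenyl cation, and benzoate is captured at C6 to give A7.
- In favour: one operation delivers the six-membered ring, the C4=C5 alkene, a C5–Br handle for C7, and the O6 benzoate in its final form. The last point is better than the chosen plan, which needs a protect/deprotect pair at O6.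
- In favour: the vinyl bromide of A7 is the equal of the triflate of 15 as a coupling handle and avoids enolate chemistry altogether.
- Against: the two termini of the allyl cation, C4 and C6, are both flanked by oxygenated carbons, so neither the site nor the face of benzoate capture is secured. Three inductively withdrawing C–O bonds should also retard ionisation.
- Against: A4 needs its silyloxy group trans to the dioxolane, which is the less direct epimer to make.
- Against: C7 must later be introduced next to a benzoate, which rules out the carbonylation/hydride sequence.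
- Against: the O1/O2 acetonide again leaves the acetate/hydroxyl choice on a cis-diol to the end.
- Comparison: the step count is probably comparable to the chosen plan, not clearly lower. In mechanism a cationic capture with two open selectivities is less predictable than a chair-controlled aldol.

Alternative 3: The cut removes two ring C–C bonds, C2–C3 and C1–C6, and leads back to methyl coumalate A8 and 2,2-dimethyl-1,3-dioxole A9. The forward key step is an inverse-demand [4+2] addition followed by retro-[4+2] decarboxylation of the bridged adduct. It gives diene A10, the same constitution and configuration as A2.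
- In favour: it is the most convergent construction. Two C–C bonds, the whole carbocycle and C7 come from two simple achiral components in one operation, which is better than one ring bond per step in the chosen plan.
- Against: both partners are achiral, so only the cis relation of C1/C2 is set and not the absolute configuration. A single enantiomer would need a chiral catalyst or a resolution, whereas the chosen plan draws three stereocentres from 1.
- Against: the product diene can react again with A9, or aromatise by losing the acetonide-derived fragment.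
- Against: the route then joins Alternative 1 at A2 and inherits all its later problems.
- Comparison: it equals Alternative 1 after the diene and is shorter than the chosen plan in ring construction. It is weaker on enantiocontrol and on oxygen differentiation.

Key step: step 9

**Remarks on the chemistry**

- Mode of closure: the cyclisation of 11 is 6-(enolendo)-exo-trig. Both carbons of the enamine C=C become ring members and the ketone stays in the ring, so an enolexo label would not describe it.
- Protecting groups: three identical benzyl ethers on the keto-aldehyde would release O1, O2 and O6 together, and a late acetonide on the cis O1/O2 pair would still leave O1, O2 and O3 indistinguishable at the acetylation. Precursor 11 therefore keeps the 6-deoxy-L-lyxo-hexos-5-ulose skeleton but carries three orthogonal ethers: PMB (4-methoxybenzyl) on the future O6, NAP (2-naphthylmethyl) on the future O1 and TBS on the future O2.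
- Mapping: the three stereocentres of 11 become C6, C1 and C2 of 25 unchanged, and the carbinol of 12 becomes C3.
- Numbering: numbers are given to the substrate line and to the three reagents whose carbon stays in 25 (16, 20, 23). Other reagents appear with SMILES in the steps. Carbocycles 15–24 carry the ring numbering and the configuration of 25 (O1/O2 cis, O2/O3 trans, O1/O6 trans).
- Assumption: compounds 2–8 are drawn as α-anomers; any β-anomer converges at 9.

## Steps

Step 1
Reactants: 1 L-rhamnose
Product: 3 allyl 2,3-O-isopropylidene-α-L-rhamnopyranoside, via allyl α-L-rhamnopyranoside 2 (not isolated)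
Conditions: allyl alcohol, AcCl (cat.), 70 °C; evaporate; Me2C(OMe)2, TsOH (cat.), acetone, rt
Reagents that add atoms: allyl alcohol, C=CCO; 2,2-dimethoxypropane, COC(C)(C)OC
Why: Fischer glycosidation under thermodynamic control should give mainly the axial α-pyranoside, and acetonide formation takes only the cis-2,3-diol, leaving O4 free; the anomeric centre is removed in step 6, so its configuration is of no consequence.

Step 2
Reactants: 3 allyl 2,3-O-isopropylidene-α-L-rhamnopyranoside
Product: 4 allyl 2,3-O-isopropylidene-4-O-(4-methoxybenzyl)-α-L-rhamnopyranoside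
Conditions: NaH, 4-MeOC6H4CH2Cl, n-Bu4NI (cat.), DMF, 0 °C to rt
Reagents that add atoms: 4-methoxybenzyl chloride, COc1ccc(CCl)cc1
Why: Williamson etherification of the only free hydroxyl; this oxygen becomes O6 of the target and receives the ether that is removed first.

Step 3
Reactants: 4 allyl 2,3-O-isopropylidene-4-O-(4-methoxybenzyl)-α-L-rhamnopyranoside
Product: 5 allyl 4-O-(4-methoxybenzyl)-α-L-rhamnopyranoside
Conditions: AcOH/H2O (4:1), 50 °C
Reagents that add atoms: none
Why: Mild acetal hydrolysis frees the cis-2,3-diol; the PMB ether and the allyl glycoside should be stable to aqueous acetic acid at this temperature.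

Step 4
Reactants: 5 allyl 4-O-(4-methoxybenzyl)-α-L-rhamnopyranoside
Product: 6 allyl 4-O-(4-methoxybenzyl)-3-O-(2-naphthylmethyl)-α-L-rhamnopyranoside
Conditions: 2-(bromomethyl)naphthalene, Ag2O, Ph2BOCH2CH2NH2 (10 mol %), MeCN, 40 °C
Reagents that add atoms: 2-(bromomethyl)naphthalene, BrCc1ccc2ccccc2c1
Why: Borinic-acid-catalysed regioselective alkylation of a pyranoside cis-diol: the tetracoordinate borinate of the 2,3-diol is alkylated at the equatorial oxygen O3, so the future O1 is marked and the axial O2 stays free.

Step 5
Reactants: 6 allyl 4-O-(4-methoxybenzyl)-3-O-(2-naphthylmethyl)-α-L-rhamnopyranoside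
Product: 7 allyl 2-O-(tert-butyldimethylsilyl)-4-O-(4-methoxybenzyl)-3-O-(2-naphthylmethyl)-α-L-rhamnopyranoside
Conditions: TBSOTf, 2,6-lutidine, CH2Cl2, 0 °C
Reagents that add atoms: tert-butyldimethylsilyl triflate, CC(C)(C)[Si](C)(C)OS(=O)(=O)C(F)(F)F
Why: Silyl triflate silylation of the remaining hindered axial hydroxyl; this oxygen becomes the free O2 of the target and is unmasked with O3 in the last step.

Step 6
Reactants: 7 allyl 2-O-(tert-butyldimethylsilyl)-4-O-(4-methoxybenzyl)-3-O-(2-naphthylmethyl)-α-L-rhamnopyranoside
Product: 9 2-O-(tert-butyldimethylsilyl)-4-O-(4-methoxybenzyl)-3-O-(2-naphthylmethyl)-L-rhamnopyranose, via prop-1-enyl glycoside 8 (not isolated)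
Conditions: [Ir(cod)(PMePh2)2]PF6 (2 mol %, H2-activated), THF, rt; then I2, NaHCO3, THF/H2O, 0 °C
Reagents that add atoms: none
Why: The iridium hydride formed from [Ir(cod)(PMePh2)2]PF6 and H2 isomerises only the O-allyl group to the enol ether, which iodine and water cleave under bicarbonate buffering; the acid-labile PMB and silyl ethers should survive these non-acidic conditions.

Step 7
Reactants: 9 2-O-(tert-butyldimethylsilyl)-4-O-(4-methoxybenzyl)-3-O-(2-naphthylmethyl)-L-rhamnopyranose
Product: 10 2-O-(tert-butyldimethylsilyl)-6-deoxy-4-O-(4-methoxybenzyl)-3-O-(2-naphthylmethyl)-L-mannitol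
Conditions: NaBH4, EtOH, 0 °C to rt
Reagents that add atoms: none
Why: NaBH4 reduces the open-chain aldehyde in equilibrium with the lactol, giving the diol in which exactly O1 and O5 are free; the low temperature limits 1,2-silyl migration.

Step 8
Reactants: 10 2-O-(tert-butyldimethylsilyl)-6-deoxy-4-O-(4-methoxybenzyl)-3-O-(2-naphthylmethyl)-L-mannitol
Product: 11 2-O-(tert-butyldimethylsilyl)-6-deoxy-4-O-(4-methoxybenzyl)-3-O-(2-naphthylmethyl)-L-lyxo-hexos-5-ulose
Conditions: (COCl)2, DMSO, CH2Cl2, −78 °C; Et3N, −78 to 0 °C
Reagents that add atoms: none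
Why: Double Swern oxidation of a sugar 1,5-diol to the 1,5-dicarbonyl compound; the cold, briefly basic work-up should not epimerise the α-oxygenated centres, and the crude product is used at once.

Step 9
Reactants: 11 2-O-(tert-butyldimethylsilyl)-6-deoxy-4-O-(4-methoxybenzyl)-3-O-(2-naphthylmethyl)-L-lyxo-hexos-5-ulose
Product: 12 (2R,3R,4S,5R)-4-(tert-butyldimethylsilyloxy)-5-hydroxy-2-(4-methoxybenzyloxy)-3-(2-naphthylmethoxy)cyclohexan-1-one
Conditions: proline (30 mol %) of the handedness matched to 11, DMSO, rt
Reagents that add atoms: none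
Why: Proline condenses with the methyl ketone of 11 to the terminal enamine, whose CH2 carbon (ring C4) adds to the aldehyde carbon (ring C3) while the carboxylic acid protonates the developing alkoxide, and hydrolysis of the iminium ion returns the catalyst and leaves 12. The closest known reaction type is the amine-catalysed intramolecular aldol of keto-aldehydes (Hajos–Parrish type), which is also the carbonyl stage of a Ferrier carbocyclisation, reached here with no mercury reagent. The ring is closed in the 6-(enolendo)-exo-trig mode, both enamine carbons becoming ring members and the aldehyde C=O lying outside the new ring. The one new stereocentre, C3, is under substrate control: in the chair transition state the PMB and NAP ethers on ring C6 and C1 are equatorial, the silyloxy group on C2 is therefore axial, and the aldehyde C=O takes the axial position anti to that C–O bond (dipole opposition of the Cornforth kind), where it can also accept the catalyst's proton. This should place the new hydroxyl axial, trans to O2 and to O1, the same sense as in Ferrier-type aldolisations. Regioselectivity is secured because the enamine towards the alkoxy-bearing carbon would be tetrasubstituted and could close only a four-membered ring, and chemoselectivity because the α-branched α-silyloxy aldehyde is a poor enamine donor. The near-neutral medium is chosen to keep the β-hydroxyl from E1cB loss.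

Step 10
Reactants: 12 (2R,3R,4S,5R)-4-(tert-butyldimethylsilyloxy)-5-hydroxy-2-(4-methoxybenzyloxy)-3-(2-naphthylmethoxy)cyclohexan-1-one
Product: 13 (2R,3R,4R,5R)-4,5-bis(tert-butyldimethylsilyloxy)-2-(4-methoxybenzyloxy)-3-(2-naphthylmethoxy)cyclohexan-1-one
Conditions: TBSOTf, 2,6-lutidine, CH2Cl2, −78 °C
Reagents that add atoms: tert-butyldimethylsilyl triflate, CC(C)(C)[Si](C)(C)OS(=O)(=O)C(F)(F)F
Why: Silyl triflate with a hindered pyridine base silylates the axial β-hydroxyl at low temperature without retro-aldol or elimination; O2 and O3 now carry the same group and can be freed together at the end.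

Step 11
Reactants: 13 (2R,3R,4R,5R)-4,5-bis(tert-butyldimethylsilyloxy)-2-(4-methoxybenzyloxy)-3-(2-naphthylmethoxy)cyclohexan-1-one
Product: 15 2,3-bis(tert-butyldimethylsilyloxy)-6-(4-methoxybenzyloxy)-1-(2-naphthylmethoxy)cyclohex-4-en-5-yl trifluoromethanesulfonate, via potassium enolate 14 (not isolated)
Conditions: KN(SiMe3)2, THF, −78 °C; then N-(5-chloro-2-pyridyl)triflimide, −78 °C
Reagents that add atoms: N-(5-chloropyridin-2-yl)-1,1,1-trifluoro-N-(trifluoromethylsulfonyl)methanesulfonamide, FC(F)(F)S(=O)(=O)N(c1ccc(Cl)cn1)S(=O)(=O)C(F)(F)F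
Why: Kinetic deprotonation by a bulky amide base should take the unhindered C4 methylene proton in preference to the tertiary α-alkoxy proton at C6, and O-sulfonylation at −78 °C traps the enolate before the C3 silyloxy group can leave.

Step 12
Reactants: 15 2,3-bis(tert-butyldimethylsilyloxy)-6-(4-methoxybenzyloxy)-1-(2-naphthylmethoxy)cyclohex-4-en-5-yl trifluoromethanesulfonate; 16 carbon monoxide
Product: 17 methyl 2,3-bis(tert-butyldimethylsilyloxy)-6-(4-methoxybenzyloxy)-1-(2-naphthylmethoxy)cyclohex-4-ene-5-carboxylate
Conditions: Pd(OAc)2 (5 mol %), PPh3, CO (1 atm), MeOH, Et3N, DMF, 50 °C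
Reagents that add atoms: carbon monoxide (16), [C-]#[O+]; methanol, CO
Why: Palladium-catalysed methoxycarbonylation of an enol triflate: oxidative addition, CO insertion and methanolysis of the acyl-palladium species install C7 on C5 with the alkene fixed at C4=C5.

Step 13
Reactants: 17 methyl 2,3-bis(tert-butyldimethylsilyloxy)-6-(4-methoxybenzyloxy)-1-(2-naphthylmethoxy)cyclohex-4-ene-5-carboxylate
Product: 18 methyl 2,3-bis(tert-butyldimethylsilyloxy)-6-hydroxy-1-(2-naphthylmethoxy)cyclohex-4-ene-5-carboxylate
Conditions: (NH4)2Ce(NO3)6, MeCN/H2O (9:1), 0 °C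
Reagents that add atoms: none
Why: Single-electron oxidation by (NH4)2Ce(NO3)6 cleaves the electron-rich PMB ether much faster than the NAP ether, so only O6 should be freed; the conjugated ester is inert to the oxidant.

Step 14
Reactants: 18 methyl 2,3-bis(tert-butyldimethylsilyloxy)-6-hydroxy-1-(2-naphthylmethoxy)cyclohex-4-ene-5-carboxylate
Product: 19 2,3-bis(tert-butyldimethylsilyloxy)-5-(hydroxymethyl)-1-(2-naphthylmethoxy)cyclohex-4-en-6-ol
Conditions: i-Bu2AlH, CH2Cl2, −78 °C; aq. potassium sodium tartrate work-up
Reagents that add atoms: none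
Why: i-Bu2AlH reduces the conjugated ester in the 1,2 sense to the allylic alcohol; no other ester is present yet, and the ethers and silyl groups are inert.

Step 15
Reactants: 19 2,3-bis(tert-butyldimethylsilyloxy)-5-(hydroxymethyl)-1-(2-naphthylmethoxy)cyclohex-4-en-6-ol; 20 benzoyl chloride
Product: 21 6-O-benzoyl-5-(benzoyloxymethyl)-2,3-bis(tert-butyldimethylsilyloxy)-1-(2-naphthylmethoxy)cyclohex-4-ene
Conditions: BzCl, pyridine, DMAP (cat.), CH2Cl2, 0 °C to rt
Reagents that add atoms: benzoyl chloride (20), O=C(Cl)c1ccccc1
Why: Nucleophile-catalysed acylation of the only two free hydroxyls, O6 and O7, which both need the benzoate of the target.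

Step 16
Reactants: 21 6-O-benzoyl-5-(benzoyloxymethyl)-2,3-bis(tert-butyldimethylsilyloxy)-1-(2-naphthylmethoxy)cyclohex-4-ene
Product: 22 6-O-benzoyl-5-(benzoyloxymethyl)-2,3-bis(tert-butyldimethylsilyloxy)cyclohex-4-en-1-ol
Conditions: DDQ, CH2Cl2/pH 7 buffer (10:1), rt
Reagents that add atoms: none
Why: Oxidative cleavage of the NAP ether by DDQ under neutral conditions, which leave allylic benzoates, silyl ethers and the alkene untouched; O1 becomes the only free hydroxyl.

Step 17
Reactants: 22 6-O-benzoyl-5-(benzoyloxymethyl)-2,3-bis(tert-butyldimethylsilyloxy)cyclohex-4-en-1-ol; 23 acetic anhydride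
Product: 24 1-O-acetyl-6-O-benzoyl-5-(benzoyloxymethyl)-2,3-bis(tert-butyldimethylsilyloxy)cyclohex-4-ene
Conditions: Ac2O, pyridine, DMAP (cat.), CH2Cl2, 0 °C
Reagents that add atoms: acetic anhydride (23), CC(=O)OC(C)=O
Why: Acetylation of the single free hydroxyl needs no selectivity; fast DMAP-catalysed acyl transfer at 0 °C should outrun any shift of the neighbouring benzoate.

Step 18
Reactants: 24 1-O-acetyl-6-O-benzoyl-5-(benzoyloxymethyl)-2,3-bis(tert-butyldimethylsilyloxy)cyclohex-4-ene
Product: 25 (1S,2S,3R,6S)-1-O-acetyl-6-O-benzoyl-5-(benzoyloxymethyl)cyclohex-4-ene-1,2,3,6-tetrol (target)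
Conditions: HF·pyridine, pyridine/THF, 0 °C to rt
Reagents that add atoms: none
Why: Fluoride-driven cleavage of both Si–O bonds in a buffered acidic medium, in which ester migration and ionisation of the allylic benzoates should not occur; no stereocentre is touched.

## Compound list

1 | L-rhamnose (6-deoxy-L-mannose, open-chain form) | C[C@H](O)[C@H](O)[C@@H](O)[C@@H](O)C=O | starting material
2 | allyl α-L-rhamnopyranoside | C[C@H]1[C@H](O)[C@@H](O)[C@@H](O)[C@H](OCC=C)O1 | intermediate
3 | allyl 2,3-O-isopropylidene-α-L-rhamnopyranoside | C[C@H]1[C@H](O)[C@@H](OC2(C)C)[C@@H](O2)[C@H](OCC=C)O1 | intermediate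
4 | allyl 2,3-O-isopropylidene-4-O-(4-methoxybenzyl)-α-L-rhamnopyranoside | C[C@H]1[C@H](OCc3ccc(OC)cc3)[C@@H](OC2(C)C)[C@@H](O2)[C@H](OCC=C)O1 | intermediate
5 | allyl 4-O-(4-methoxybenzyl)-α-L-rhamnopyranoside | C[C@H]1[C@H](OCc2ccc(OC)cc2)[C@@H](O)[C@@H](O)[C@H](OCC=C)O1 | intermediate
6 | allyl 4-O-(4-methoxybenzyl)-3-O-(2-naphthylmethyl)-α-L-rhamnopyranoside | C[C@H]1[C@H](OCc2ccc(OC)cc2)[C@@H](OCc2ccc3ccccc3c2)[C@@H](O)[C@H](OCC=C)O1 | intermediate
7 | allyl 2-O-(tert-butyldimethylsilyl)-4-O-(4-methoxybenzyl)-3-O-(2-naphthylmethyl)-α-L-rhamnopyranoside | C[C@H]1[C@H](OCc2ccc(OC)cc2)[C@@H](OCc2ccc3ccccc3c2)[C@@H](O[Si](C)(C)C(C)(C)C)[C@H](OCC=C)O1 | intermediate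
8 | (E)-prop-1-enyl 2-O-(tert-butyldimethylsilyl)-4-O-(4-methoxybenzyl)-3-O-(2-naphthylmethyl)-α-L-rhamnopyranoside | C[C@H]1[C@H](OCc2ccc(OC)cc2)[C@@H](OCc2ccc3ccccc3c2)[C@@H](O[Si](C)(C)C(C)(C)C)[C@H](O/C=C/C)O1 | intermediate
9 | 2-O-(tert-butyldimethylsilyl)-4-O-(4-methoxybenzyl)-3-O-(2-naphthylmethyl)-L-rhamnopyranose (anomeric mixture) | C[C@H]1[C@H](OCc2ccc(OC)cc2)[C@@H](OCc2ccc3ccccc3c2)[C@@H](O[Si](C)(C)C(C)(C)C)C(O)O1 | intermediate
10 | 2-O-(tert-butyldimethylsilyl)-6-deoxy-4-O-(4-methoxybenzyl)-3-O-(2-naphthylmethyl)-L-mannitol (O1 and O5 free) | C[C@H](O)[C@H](OCc1ccc(OC)cc1)[C@@H](OCc1ccc2ccccc2c1)[C@@H](O[Si](C)(C)C(C)(C)C)CO | intermediate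
11 | 2-O-(tert-butyldimethylsilyl)-6-deoxy-4-O-(4-methoxybenzyl)-3-O-(2-naphthylmethyl)-L-lyxo-hexos-5-ulose | CC(=O)[C@H](OCc1ccc(OC)cc1)[C@@H](OCc1ccc2ccccc2c1)[C@@H](O[Si](C)(C)C(C)(C)C)C=O | intermediate
12 | (2R,3R,4S,5R)-4-(tert-butyldimethylsilyloxy)-5-hydroxy-2-(4-methoxybenzyloxy)-3-(2-naphthylmethoxy)cyclohexan-1-one (ketone = ring C5, carbinol = ring C3 of 25) | C1C(=O)[C@H](OCc2ccc(OC)cc2)[C@@H](OCc2ccc3ccccc3c2)[C@@H](O[Si](C)(C)C(C)(C)C)[C@@H]1O | intermediate
13 | (2R,3R,4R,5R)-4,5-bis(tert-butyldimethylsilyloxy)-2-(4-methoxybenzyloxy)-3-(2-naphthylmethoxy)cyclohexan-1-one | C1C(=O)[C@H](OCc2ccc(OC)cc2)[C@@H](OCc2ccc3ccccc3c2)[C@@H](O[Si](C)(C)C(C)(C)C)[C@@H]1O[Si](C)(C)C(C)(C)C | intermediate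
14 | potassium C4=C5 enolate of 13 | C1=C([O-])[C@H](OCc2ccc(OC)cc2)[C@@H](OCc2ccc3ccccc3c2)[C@@H](O[Si](C)(C)C(C)(C)C)[C@@H]1O[Si](C)(C)C(C)(C)C.[K+] | intermediate
15 | 2,3-bis(tert-butyldimethylsilyloxy)-6-(4-methoxybenzyloxy)-1-(2-naphthylmethoxy)cyclohex-4-en-5-yl trifluoromethanesulfonate (O1/O2 cis, O2/O3 trans, O1/O6 trans) | C1=C(OS(=O)(=O)C(F)(F)F)[C@H](OCc2ccc(OC)cc2)[C@@H](OCc2ccc3ccccc3c2)[C@@H](O[Si](C)(C)C(C)(C)C)[C@@H]1O[Si](C)(C)C(C)(C)C | intermediate
16 | carbon monoxide | [C-]#[O+] | starting material
17 | methyl 2,3-bis(tert-butyldimethylsilyloxy)-6-(4-methoxybenzyloxy)-1-(2-naphthylmethoxy)cyclohex-4-ene-5-carboxylate | C1=C(C(=O)OC)[C@H](OCc2ccc(OC)cc2)[C@@H](OCc2ccc3ccccc3c2)[C@@H](O[Si](C)(C)C(C)(C)C)[C@@H]1O[Si](C)(C)C(C)(C)C | intermediate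
18 | methyl 2,3-bis(tert-butyldimethylsilyloxy)-6-hydroxy-1-(2-naphthylmethoxy)cyclohex-4-ene-5-carboxylate | C1=C(C(=O)OC)[C@H](O)[C@@H](OCc2ccc3ccccc3c2)[C@@H](O[Si](C)(C)C(C)(C)C)[C@@H]1O[Si](C)(C)C(C)(C)C | intermediate
19 | 2,3-bis(tert-butyldimethylsilyloxy)-5-(hydroxymethyl)-1-(2-naphthylmethoxy)cyclohex-4-en-6-ol | C1=C(CO)[C@H](O)[C@@H](OCc2ccc3ccccc3c2)[C@@H](O[Si](C)(C)C(C)(C)C)[C@@H]1O[Si](C)(C)C(C)(C)C | intermediate
20 | benzoyl chloride | O=C(Cl)c1ccccc1 | starting material
21 | 6-O-benzoyl-5-(benzoyloxymethyl)-2,3-bis(tert-butyldimethylsilyloxy)-1-(2-naphthylmethoxy)cyclohex-4-ene | C1=C(COC(=O)c2ccccc2)[C@H](OC(=O)c2ccccc2)[C@@H](OCc2ccc3ccccc3c2)[C@@H](O[Si](C)(C)C(C)(C)C)[C@@H]1O[Si](C)(C)C(C)(C)C | intermediate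
22 | 6-O-benzoyl-5-(benzoyloxymethyl)-2,3-bis(tert-butyldimethylsilyloxy)cyclohex-4-en-1-ol | C1=C(COC(=O)c2ccccc2)[C@H](OC(=O)c2ccccc2)[C@@H](O)[C@@H](O[Si](C)(C)C(C)(C)C)[C@@H]1O[Si](C)(C)C(C)(C)C | intermediate
23 | acetic anhydride | CC(=O)OC(C)=O | starting material
24 | 1-O-acetyl-6-O-benzoyl-5-(benzoyloxymethyl)-2,3-bis(tert-butyldimethylsilyloxy)cyclohex-4-ene | C1=C(COC(=O)c2ccccc2)[C@H](OC(=O)c2ccccc2)[C@@H](OC(C)=O)[C@@H](O[Si](C)(C)C(C)(C)C)[C@@H]1O[Si](C)(C)C(C)(C)C | intermediate
25 | (1S,2S,3R,6S)-1-O-acetyl-6-O-benzoyl-5-(benzoyloxymethyl)cyclohex-4-ene-1,2,3,6-tetrol | CC(=O)O[C@H]1[C@@H](O)[C@H](O)C=C(COC(=O)c2ccccc2)[C@@H]1OC(=O)c1ccccc1 | target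

## Step count and least certain steps

Total: 18 steps. Longest linear sequence: 18 steps (1 → 25); the route is fully linear, with 16, 20 and 23 entering as reagents.

**Step 9 (key step).** What may go wrong: insufficient facial discrimination in the C3–C4 bond formation, loss of the new hydroxyl by E1cB elimination under amine catalysis, or epimerisation next to either carbonyl through enamine exchange. The fallback sets out from 11 and rejoins at 12, and it turns the elimination into the intended path. Aldol condensation of 11 (pyrrolidine, AcOH, CH2Cl2, rt) should give the cyclohexenone F1, on which both possible carbinol configurations converge. Copper-catalysed conjugate borylation (bis(pinacolato)diboron, CuCl, NaOt-Bu, bis(2-diphenylphosphinophenyl) ether, MeOH, THF, rt) should add boron to ring C3 anti to the neighbouring C2 silyloxy group and give the β-boryl ketone F2. Oxidation with NaBO3·4H2O in THF/H2O, with retention at carbon, then returns 12.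

**Step 11.** What may go wrong: expulsion of the C3 silyloxy group from the enolate (the axial C–O bond is aligned with the enolate π system), or competing deprotonation on the C6 side. The fallback sets out from 13 and rejoins at 19 without any enolate. Methylene transfer from the sulfonium ylide (Me3SI, KN(SiMe3)2, THF, −10 °C; Corey–Chaykovsky) should give the spiro-epoxide F6. Base-induced epoxide-to-allylic-alcohol isomerisation with diethylaluminium 2,2,6,6-tetramethylpiperidide (from Et2AlCl and lithium 2,2,6,6-tetramethylpiperidide, toluene, 0 °C) should remove the less hindered C4 proton and give the allylic alcohol F7, which already has C7 and the C4=C5 alkene. Cleavage of its PMB ether with (NH4)2Ce(NO3)6 in MeCN/H2O at 0 °C, where water intercepts the benzylic cation before the neighbouring hydroxyl can, leads to 19.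

**Step 13.** What may go wrong: concurrent cleavage of the NAP ether, or loss of a silyl ether in the acidic oxidising medium. The fallback sets out from 17 and rejoins at 24 and no longer needs the two benzyl-type ethers to be distinguished. Excess DDQ in CH2Cl2/H2O should remove both ethers and give the 1,6-diol ester F8, and i-Bu2AlH should reduce it to the 1,6,7-triol F9. Me2C(OMe)2 with pyridinium p-toluenesulfonate should close the six-membered acetal across the 1,3-related O6 and O7 to the 6,7-O-isopropylidene acetal F10, because the trans-vicinal O1/O6 pair would need a strained trans-fused five-membered ring. Ac2O in pyridine should then give the O1 acetate F11, AcOH/H2O at rt should open the acetal to the 6,7-diol F12, and BzCl in pyridine should give 24.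

**Step 4.** What may go wrong: incomplete discrimination between O3 and O2, or double alkylation. The fallback sets out from 5 and rejoins at 6 and fixes the regiochemistry through orthoester opening. MeC(OEt)3 with TsOH (cat.) in MeCN should give the cyclic orthoacetate F3, and aqueous AcOH at rt should open it to the axial ester, the 2-O-acetate F4. 2-Naphthylmethyl trichloroacetimidate with TMSOTf (cat.) in CH2Cl2 at −40 °C should alkylate the free O3 under acid, where the acetate does not migrate, and give the 2-O-acetyl 3-O-naphthylmethyl ether F5. NaOMe in MeOH then removes the acetate and gives 6.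

## Further compounds

F1 | step 9 | 4-(tert-butyldimethylsilyloxy)-6-(4-methoxybenzyloxy)-5-(2-naphthylmethoxy)cyclohex-2-en-1-one (three stereocentres as in 11) | O=C1C=C[C@H](O[Si](C)(C)C(C)(C)C)[C@H](OCc2ccc3ccccc3c2)[C@H]1OCc1ccc(OC)cc1
F2 | step 9 | 4-(tert-butyldimethylsilyloxy)-2-(4-methoxybenzyloxy)-3-(2-naphthylmethoxy)-5-(4,4,5,5-tetramethyl-1,3,2-dioxaborolan-2-yl)cyclohexan-1-one (boron trans to the 4-silyloxy group) | C1C(=O)[C@H](OCc2ccc(OC)cc2)[C@@H](OCc2ccc3ccccc3c2)[C@@H](O[Si](C)(C)C(C)(C)C)[C@@H]1B4OC(C)(C)C(C)(C)O4
F3 | step 4 | allyl 2,3-O-(1-ethoxyethylidene)-4-O-(4-methoxybenzyl)-α-L-rhamnopyranoside | C[C@H]1[C@H](OCc3ccc(OC)cc3)[C@@H](OC2(C)OCC)[C@@H](O2)[C@H](OCC=C)O1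
F4 | step 4 | allyl 2-O-acetyl-4-O-(4-methoxybenzyl)-α-L-rhamnopyranoside | C[C@H]1[C@H](OCc2ccc(OC)cc2)[C@@H](O)[C@@H](OC(C)=O)[C@H](OCC=C)O1
F5 | step 4 | allyl 2-O-acetyl-4-O-(4-methoxybenzyl)-3-O-(2-naphthylmethyl)-α-L-rhamnopyranoside | C[C@H]1[C@H](OCc2ccc(OC)cc2)[C@@H](OCc2ccc3ccccc3c2)[C@@H](OC(C)=O)[C@H](OCC=C)O1
F6 | step 11 | spiro-epoxide of 13 (1-oxaspiro[2.5]octane; the spiro carbon is ring C5, configuration there open) | C1C2(CO2)[C@H](OCc3ccc(OC)cc3)[C@@H](OCc3ccc4ccccc4c3)[C@@H](O[Si](C)(C)C(C)(C)C)[C@@H]1O[Si](C)(C)C(C)(C)C
F7 | step 11 | 2,3-bis(tert-butyldimethylsilyloxy)-5-(hydroxymethyl)-6-(4-methoxybenzyloxy)-1-(2-naphthylmethoxy)cyclohex-4-ene | C1=C(CO)[C@H](OCc2ccc(OC)cc2)[C@@H](OCc2ccc3ccccc3c2)[C@@H](O[Si](C)(C)C(C)(C)C)[C@@H]1O[Si](C)(C)C(C)(C)C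
F8 | step 13 | methyl 2,3-bis(tert-butyldimethylsilyloxy)-1,6-dihydroxycyclohex-4-ene-5-carboxylate | C1=C(C(=O)OC)[C@H](O)[C@@H](O)[C@@H](O[Si](C)(C)C(C)(C)C)[C@@H]1O[Si](C)(C)C(C)(C)C
F9 | step 13 | 2,3-bis(tert-butyldimethylsilyloxy)-5-(hydroxymethyl)cyclohex-4-ene-1,6-diol | C1=C(CO)[C@H](O)[C@@H](O)[C@@H](O[Si](C)(C)C(C)(C)C)[C@@H]1O[Si](C)(C)C(C)(C)C
F10 | step 13 | 6,7-O-isopropylidene acetal of F9 (1,3-dioxane across O6 and O7, O1 free) | C1=C2COC(C)(C)O[C@@H]2[C@@H](O)[C@@H](O[Si](C)(C)C(C)(C)C)[C@@H]1O[Si](C)(C)C(C)(C)C
F11 | step 13 | 1-O-acetyl-6,7-O-isopropylidene derivative | C1=C2COC(C)(C)O[C@@H]2[C@@H](OC(C)=O)[C@@H](O[Si](C)(C)C(C)(C)C)[C@@H]1O[Si](C)(C)C(C)(C)C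
F12 | step 13 | 1-O-acetyl-2,3-bis(tert-butyldimethylsilyloxy)-5-(hydroxymethyl)cyclohex-4-en-6-ol | C1=C(CO)[C@H](O)[C@@H](OC(C)=O)[C@@H](O[Si](C)(C)C(C)(C)C)[C@@H]1O[Si](C)(C)C(C)(C)C
A1 | alternative 1 | (−)-shikimic acid | C1[C@H]([C@@H]([C@@H](C=C1C(=O)O)O)O)O
A2 | alternative 1 | methyl (3R,4S)-3,4-(isopropylidenedioxy)cyclohexa-1,5-diene-1-carboxylate | CC1(C)O[C@H]2[C@@H](O1)C=CC(C(=O)OC)=C2
A3 | alternative 1 | bicyclic endoperoxide ester of A2 (peroxide bridging C3 and C6, anti to the dioxolane) | CC1(C)O[C@H]2[C@@H](O1)[C@H]3C=C(C(=O)OC)[C@@H]2OO3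
A4 | alternative 2 | 3-(tert-butyldimethylsilyloxy)-4,5-(isopropylidenedioxy)cyclopent-1-ene (silyloxy trans to the dioxolane) | CC1(C)O[C@H]2[C@@H](O1)[C@H](O[Si](C)(C)C(C)(C)C)C=C2
A5 | alternative 2 | 6,6-dibromo-2-(tert-butyldimethylsilyloxy)-3,4-(isopropylidenedioxy)bicyclo[3.1.0]hexane (cyclopropane drawn anti to the dioxolane) | CC1(C)O[C@H]2[C@@H](O1)[C@H](O[Si](C)(C)C(C)(C)C)[C@H]3[C@@H]2C3(Br)Br
A6 | alternative 2 | silver benzoate, AgO2CPh | [Ag+].[O-]C(=O)c1ccccc1
A7 | alternative 2 | 2-bromocyclohex-2-enyl benzoate carrying the O1/O2 acetonide and the O3 silyl ether | CC1(C)O[C@H]2[C@@H](O1)[C@H](O[Si](C)(C)C(C)(C)C)C=C(Br)[C@@H]2OC(=O)c1ccccc1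
A8 | alternative 3 | methyl coumalate (methyl 2-oxo-2H-pyran-5-carboxylate) | COC(=O)C1=COC(=O)C=C1
A9 | alternative 3 | 2,2-dimethyl-1,3-dioxole | CC1(C)OC=CO1
A10 | alternative 3 | methyl (3R,4S)-3,4-(isopropylidenedioxy)cyclohexa-1,5-diene-1-carboxylate (same compound as A2) | CC1(C)O[C@H]2[C@@H](O1)C=CC(C(=O)OC)=C2
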